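## Retrosynthetic overview

1. Target ⇒ the C5–O and C1′–O bonds are cut together: syn-dihydroxylation of the exocyclic E-olefin of a (4R)-4-acetoxy-5-pentadecylidenecyclopentenone, from the face anti to the acetate.
2. That dienone acetate ⇒ the ester C–O bond and, behind it, the C4–O and C1=O bonds, both from one O2: singlet-oxygen [4+2] addition to 6-tetradecylfulvene, then catalyst-controlled Kornblum–DeLaMare opening of the endoperoxide (sets C4 and the E geometry).
3. Fulvene ⇒ cyclopentadiene + pentadecanal (condensation, the only C–C bond made); cyclopentadiene ⇐ dicyclopentadiene.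
4. Rings: the carbocycle is bought, not built. The only ring formed is the transient dioxabicyclo[2.2.1]heptene from the O2 cycloaddition, opened in the same flask.

Ring numbering used throughout: C1 = C=O, C4 = CH–OAc, C5 = quaternary carbinol carbon, C1′ = side-chain carbinol carbon.

Assumption: cyclopentadiene is not sold as the monomer, so cracking of its commercial dimer is counted as step 1; pentadecanal is bought as such.
Assumption: the cupreidine-series catalyst is written for step 3; if a first analytical run shows the (4S) sense, the pseudo-enantiomeric cupreine-series catalyst is used instead.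
Assumption: compound numbers follow the order of appearance in the forward steps below.

## Route

Step 1
Reactants: 1 endo-dicyclopentadiene
Product: 2 cyclopenta-1,3-diene
Conditions: neat, 170 °C, distil through a Vigreux column into a −78 °C receiver; use at once
Reagents that add atoms: none
Why: retro-Diels–Alder cracking, in which each molecule of the dimer splits into two molecules of the monomer and the equilibrium is drained by distilling off the low-boiling monomer (bp 41 °C); no stereocentre is involved.

Step 2
Reactants: 2 cyclopenta-1,3-diene; 3 pentadecanal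
Product: 4 6-tetradecylfulvene (5-pentadecylidenecyclopenta-1,3-diene)
Conditions: pyrrolidine (1.5 equiv), MeOH/THF, 0 °C → rt; AcOH quench; pentane extraction, short neutral alumina plug; store cold, use within a day
Reagents that add atoms: none
Why: pyrrolidine-mediated (Stone–Little) fulvene condensation, a Knoevenagel-type process in which cyclopentadienide adds to the pyrrolidine-derived iminium ion of the aldehyde and loss of pyrrolidine gives the exocyclic olefin, and which tolerates enolisable aliphatic aldehydes; the fulvene is planar and achiral, so no stereocentre is set.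

Step 3
Reactants: 4 6-tetradecylfulvene
Product: 7 (4R,5E)-4-acetoxy-5-pentadecylidenecyclopent-2-en-1-one, via fulvene endoperoxide 5 (not isolated), via hydroxy dienone 6 (not isolated)
Conditions: O2, TPP (0.5 mol %), white LED, CH2Cl2, −78 °C; lamp off, Ar purge; 9-O-benzylcupreidine (20 mol %), −45 °C, 16 h (until 5 is consumed); then Ac2O, pyridine, DMAP (5 mol %), −45 → 0 °C
Reagents that add atoms: oxygen O=O; acetic anhydride CC(=O)OC(C)=O
Why: Proposed new method: an enantiomer-sorting Kornblum–DeLaMare rearrangement of the racemic fulvene endoperoxide under a bifunctional cinchona base, in which (after the [4+2] addition of singlet oxygen has made both ring C–O bonds) the quinuclidine nitrogen removes only the bridgehead C–H of one absolute sense while the 6′-OH hydrogen-bonds the leaving peroxide oxygen (E2-type O–O cleavage), so that the endoperoxide enantiomer whose selected C–H lies anti to the alkyl chain gives the E dienone with the untouched C–O bond as the (4R) carbinol, the mirror-image endoperoxide can only give the Z isomer (removed on silica after the in-flask DMAP-catalysed acetylation), and the closest known reaction types are the triethylamine-induced rearrangement of fulvene endoperoxides to racemic 4-hydroxy-5-alkylidenecyclopentenones and the cinchona-base desymmetrisation of meso bicyclic endoperoxides.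

Step 4
Reactants: 7 (4R,5E)-4-acetoxy-5-pentadecylidenecyclopent-2-en-1-one
Product: 8 (4R,5S)-4-acetoxy-5-hydroxy-5-[(1S)-1-hydroxypentadecyl]cyclopent-2-en-1-one
Conditions: OsO4 (2 mol %), NMO (1.3 equiv), citric acid (1 equiv), t-BuOH/acetone/H2O, 0 °C → rt; stop at full conversion of 7
Reagents that add atoms: osmium tetroxide O=[Os](=O)(=O)=O (catalytic, delivers both oxygens); N-methylmorpholine N-oxide C[N+]1([O-])CCOCC1; water O
Why: acid-buffered Upjohn-type osmium-catalysed syn-dihydroxylation, in which the [3+2] addition of OsO4 takes the more electron-rich trisubstituted exocyclic olefin rather than the ring enone C=C and comes in anti to the allylic C4 acetate, so that C5–OH is trans to the acetate (5S) and, both oxygens going to one face of the E-olefin, C1′ is S, while the citric acid speeds osmate hydrolysis of the electron-poor olefin and suppresses acetyl migration.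

## Compound list

1 | endo-dicyclopentadiene (3a,4,7,7a-tetrahydro-4,7-methano-1H-indene; racemic, one enantiomer drawn) | C1C=C[C@@H]2[C@H]1[C@H]1C[C@@H]2C=C1 | starting material
2 | cyclopenta-1,3-diene | C1C=CC=C1 | intermediate
3 | pentadecanal | CCCCCCCCCCCCCCC=O | starting material
4 | 6-tetradecylfulvene (5-pentadecylidenecyclopenta-1,3-diene; achiral) | CCCCCCCCCCCCCCC=C1C=CC=C1 | intermediate
5 | 7-pentadecylidene-2,3-dioxabicyclo[2.2.1]hept-5-ene (fulvene endoperoxide, racemic, not isolated; drawn is the enantiomer that gives 6, alkyl chain anti to the bridgehead that becomes C=O) | CCCCCCCCCCCCCC/C=C1/[C@@H]2C=C[C@H]1OO2 | intermediate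
6 | (4R,5E)-4-hydroxy-5-pentadecylidenecyclopent-2-en-1-one (not isolated) | CCCCCCCCCCCCCC/C=C1/C(=O)C=C[C@H]1O | intermediate
7 | (4R,5E)-4-acetoxy-5-pentadecylidenecyclopent-2-en-1-one | CCCCCCCCCCCCCC/C=C1/C(=O)C=C[C@H]1OC(C)=O | intermediate
8 | (4R,5S)-4-acetoxy-5-hydroxy-5-[(1S)-1-hydroxypentadecyl]cyclopent-2-en-1-one (CNP0238439.2; acetate trans to the 5-OH, cis to the side chain) | CCCCCCCCCCCCCC[C@H](O)[C@@]1(O)C(=O)C=C[C@H]1OC(C)=O | target

## Step count and risks

Total steps: 4. Longest linear sequence: 4 (1 → 2 → 4 → 7 → 8; pentadecanal 3 enters at step 2).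

Three steps most likely to fail:

**Step 3 (proposed new step).** The endoperoxide 5 decomposes above about −20 °C, so the chiral base must turn over at −45 °C. Incomplete site control would lower the ee of the E product, and at best half of 5 ends as the E isomer. The fallback uses known chemistry; it sets out from fulvene 4 and comes back at acetate 7. Photooxygenation as in step 3 gives endoperoxide 5, which triethylamine (CH2Cl2, −78 → −20 °C) rearranges to racemic (E)-4-hydroxy-5-pentadecylidenecyclopent-2-en-1-one F1, freed from the minor Z isomer on silica. Lipase-catalysed transesterification (Burkholderia cepacia lipase, vinyl acetate, MTBE, 30 °C, stopped near 50 % conversion) acetylates the R alcohol, as the usual secondary-alcohol rule predicts, to give 7. It leaves (4S,5E)-4-hydroxy-5-pentadecylidenecyclopent-2-en-1-one F2, which is separated. Should the enzyme prefer the other enantiomer, the unreacted alcohol is 6 and is acetylated chemically to 7.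

**Step 4.** Risks are incomplete facial control by the small acetate, attack on the ring enone, and acetyl migration to the new hydroxyls. The fallback changes the order of events and the protecting groups; it sets out from hydroxy dienone 6 (isolated by leaving the anhydride out of step 3) and comes back at target 8.
- TBSCl and imidazole in DMF give (4R,5E)-4-(tert-butyldimethylsilyloxy)-5-pentadecylidenecyclopent-2-en-1-one F3.
- OsO4/NMO then gives, anti to the bulky silyl ether and with no acyl group to migrate, (4R,5S)-4-(tert-butyldimethylsilyloxy)-5-hydroxy-5-[(1S)-1-hydroxypentadecyl]cyclopent-2-en-1-one F4.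
- 2-Methoxypropene and PPTS close the C5/C1′ diol to the silyl ether acetonide F5.
- HF·pyridine in THF frees the C4 hydroxyl to give the acetonide alcohol F6.
- Ac2O, pyridine and DMAP give the acetonide acetate F7.
- 80 % aqueous acetic acid at 40 °C removes the acetonide to give 8.

**Step 2.** Risks are self-aldol of the long-chain aldehyde under amine and polymerisation or double-bond isomerisation of the monoalkylfulvene. The fallback builds the fulvene by organolithium addition to an aminofulvene; it sets out from cyclopentadiene 2 and comes back at fulvene 4. Cyclopentadiene and N,N-dimethylformamide dimethyl acetal (neat, 20–40 °C) give 6-(dimethylamino)fulvene F8. Tetradecyllithium F9 (from 1-bromotetradecane and lithium metal in Et2O) adds to C6 of F8 (THF, 0 °C) to give lithium [1-(dimethylamino)pentadecyl]cyclopentadienide F10. Acetic acid work-up protonates F10, and the aminoalkylcyclopentadiene loses dimethylamine to give 4.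

## Further compounds

F1 | step 3 | racemic (E)-4-hydroxy-5-pentadecylidenecyclopent-2-en-1-one | CCCCCCCCCCCCCC/C=C1/C(=O)C=CC1O
F2 | step 3 | (4S,5E)-4-hydroxy-5-pentadecylidenecyclopent-2-en-1-one | CCCCCCCCCCCCCC/C=C1/C(=O)C=C[C@@H]1O
F3 | step 4 | (4R,5E)-4-(tert-butyldimethylsilyloxy)-5-pentadecylidenecyclopent-2-en-1-one | CCCCCCCCCCCCCC/C=C1/C(=O)C=C[C@H]1O[Si](C)(C)C(C)(C)C
F4 | step 4 | (4R,5S)-4-(tert-butyldimethylsilyloxy)-5-hydroxy-5-[(1S)-1-hydroxypentadecyl]cyclopent-2-en-1-one | CCCCCCCCCCCCCC[C@H](O)[C@@]1(O)C(=O)C=C[C@H]1O[Si](C)(C)C(C)(C)C
F5 | step 4 | 5,1′-O-isopropylidene acetal (acetonide) of F4 | CCCCCCCCCCCCCC[C@@H]1OC(C)(C)O[C@@]12C(=O)C=C[C@H]2O[Si](C)(C)C(C)(C)C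
F6 | step 4 | desilylated acetonide alcohol (4-OH free) | CCCCCCCCCCCCCC[C@@H]1OC(C)(C)O[C@@]12C(=O)C=C[C@H]2O
F7 | step 4 | 4-O-acetyl acetonide (5,1′-O-isopropylidene derivative of 8) | CCCCCCCCCCCCCC[C@@H]1OC(C)(C)O[C@@]12C(=O)C=C[C@H]2OC(C)=O
F8 | step 2 | 6-(dimethylamino)fulvene | CN(C)C=C1C=CC=C1
F9 | step 2 | tetradecyllithium | [Li]CCCCCCCCCCCCCC
F10 | step 2 | lithium [1-(dimethylamino)pentadecyl]cyclopentadienide (racemic) | CCCCCCCCCCCCCCC(N(C)C)[c-]1cccc1.[Li+]
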